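A fraction of the charge per minute is the unit in which the violet run speaks, and since that run is this very flask, I started from it.

| setting | violet | flask |
|---|---|---|
| starting material | 0.050 M | 0.050 M |
| second substrate | 1.8 equiv | 1.80 equiv |
| enzyme | 0.01 mol% | 0.01 mol% |
| remark | the very flask that is asked about, followed so far |  |

violet run (percent of the starting material charged)

| time / min | target / % | starting material / % |
|---|---|---|
| 5.00 | 12 | 92 |
| 15.0 | 26 | 73 |
| 25.0 | 34 | 66 |
| 40.0 | 40 | 58 |
| 50.0 | 44 | 55 |

(each reading ± 1.5 percentage points)

- the analysis behind the earlier runs scatters by 1.5 percentage points, standard deviation
- no earlier run changes the charge of second substrate; that part of a forecast is a guess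

* apparent order in second substrate when 20% of the starting material are converted (percent change of the rate of making target for one percent more second substrate charged)

Over the first 5.00 min the target rose at 0.0240 min⁻¹, around a target of 6.00%, and between 40.0 min and 50.0 min at 0.00400 min⁻¹, around 42.0%. Drawing a straight line of rate against target, I read a relaxation lifetime of 18.0 min and a plateau near 49.2%, both readings carrying the scatter of 1.5 percentage points.

I then asked what would have to be true for the order in second substrate to stay below one. I took the net rate as a forward rate minus a backward rate, with the backward share growing as target over starting material times second substrate, and with the read plateau as the balance point. At 20% conversion that share came to 0.211. One percent more second substrate charged meant 1.12 percent more present there. The apparent order is therefore this stretch times the forward order plus share over one minus share. The part that stands apart from the forward order, the stretch times share over one minus share, I call the reversal lift, 0.301. The order stays below one if the forward order is under 0.621. No run varied the charge, so a forward order between 0 and 1 put the order between 0.301 and 1.43, and I committed to the middle, 0.863.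

The forecast, 0.5, stood lower than my figure, with the remark “Reversibility could push it slightly above 1 at fixed conversion”; the flask gives 1.2.

    starting material + enzyme ⇌ starting complex (K = 200 M⁻¹, k = 3.10 × 10⁵ M⁻¹ min⁻¹)
    second substrate + starting complex ⇌ ternary complex (K = 4.50 M⁻¹, k = 26000 M⁻¹ s⁻¹)
    ternary complex ⇌ enzyme + target (K = 0.0140 M, k = 780 min⁻¹)

In this flask the target stands at 45.6% after 1.50 h and at 45.8% after 30.0 h. With that last target of this flask as the balance point, the share at 20% conversion comes to 0.248 and the reversal lift to 0.371, where my read plateau had given 0.301; taking this new lift from 1.2 and dividing by the stretch of 1.12 leaves, on my reckoning, a forward order of 0.746, higher than the crossing, which now stands at 0.559.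

The numbers in the tables stem from a simulated flask from invented constants; scatter was added.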